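# Design of a total synthesis of CNP0326102.1 (compound 17)

## The problem

Compound 17 is one cyclohexene ring with one exocyclic carbon. In the numbering used throughout, C1 is the tertiary carbinol that carries C7 (the benzoyloxymethyl carbon), C2 bears a benzoate, C3 a free hydroxyl, C4=C5 is the alkene and C6 bears chlorine; α is the ring face of the C1 hydroxyl and β the face of C7. No ring has to be joined to another and the seven skeletal carbons are those of benzoic acid, so the task is to place five heteroatom substituents on a C7 frame in the right order and on the right faces. The four stereocentres are C1 (R), C2 (R), C3 (S) and C6 (R). O1 and O2 are α and cis, and O3 and Cl are β, which makes C2/C3 and C1/C6 trans pairs and puts O3 and Cl cis across the alkene. C1 is the only fully substituted centre and the natural control element, because its hydroxyl can hold a metal oxidant on the α face of a neighbouring alkene and can itself attack C6 from the α side; both trans pairs are what anti opening of an α-epoxide leaves behind. Several groups limit the chemistry: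
- the secondary allylic chloride can be substituted with allylic shift or epimerised by free chloride;
- base closes the chlorohydrin C1–OH/C6–Cl to an epoxide;
- the benzoates on O2 and O7 can migrate to the free O3 and O1 under base, and these four oxygens must be told apart;
- at nearly every stage the ring is one or two eliminations away from an arene.

The enabling feature is that C1 is flanked by C2 and C6. In the achiral dienol 8 a mirror plane through C7, C1 and C4 makes the alkenes C2=C3 and C6=C5 enantiotopic, whereas 17 has oxidised them differently (two oxygens on one, chlorine plus an alkene shift on the other). One epoxidation that is tied to the C1 hydroxyl and chooses one alkene therefore makes C1, C2 and C3 stereogenic at once.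

## Retrosynthesis

**17 from 16.** The last cut is the acyl–oxygen bond of an acetate on O3.
- O3 stays masked to the end because a free hydroxyl beside the C2 benzoate would allow acyl migration in the basic step 10.
- O3 enters the molecule as acetate anyway, so the mask costs one step. A silyl or benzyl ether would cost two.
- The forward reaction must remove an acetate beside two benzoates, without base (chlorohydrin) and without strong nucleophiles (allylic chloride). This points to acid-catalysed methanolysis.

**16 from 15.** The C6–Cl bond is cut.
- Chlorine and O1 are trans and, in the half-chair with every other group equatorial, diaxial. That is the result expected from a protic chloride opening of the C1–C6 vinyl epoxide 15.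
- The neighbouring cut is displacement of an activated α-oxygen at C6 with inversion. It asks chloride to attack a carbon next to the quaternary C1 (a neopentyl-like site) while the open allylic terminus C4 is on offer.
- In 15 the same carbon is the secondary, allylic end of a strained ring, and C1 is tertiary and flanked by two acyloxy-bearing carbons.
- 15 has one heteroatom less and no base-labile chlorohydrin. The forward step must be anti and C6-selective.

**15 from 13, and 13 from 12.** First the O1–C6 bond and the C4=C5 π bond are cut, giving the 5,6-dibromide 13. Then C5–Br and C6–Br are cut, giving the cyclohexene 12. Three neighbouring cuts were weighed on the half-chair of 12, in which O2, O3 and C7 are equatorial, O1 is pseudoaxial α and the only pseudoaxial hydrogen at C4 is β.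
- A singlet-oxygen ene reaction is regiochemically clean, since C1 has no hydrogen. It is suprafacial and takes the perpendicular C4–H, so it favours the β face at C6 while hydrogen bonding to O1 pulls to the α face. This deactivated cis-disubstituted alkene is also a slow partner.
- Hydroxyl-directed epoxidation followed by selenide opening and selenoxide elimination is face-secure. However, diaxial opening of an α-epoxide in that half-chair calls for attack at the hindered C6, and attack at C5 needs the all-axial conformer.
- Bromination has no such conflict. A β-bromonium ion opened by bromide at the unhindered C5 from the α face is both the diaxial and the sterically preferred path.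

In 13 every later event is anti-periplanar: O1 (axial α) against C6–Br (axial β), and C5–Br (axial α) against C4–H (axial β). Compound 12 is simpler by one ring and two stereocentres.

**12 from 11 and 7, and 11 from 10.** The benzoyl–O2 bond is cut first; the secondary O2 is easily told from the tertiary O1. Then the C3–OAc bond is cut back to the α-epoxide 10.
- The trans O2/O3 pair requires inversion at one carbon only. This must be C3, because O2 has to stay cis to O1.
- C3 is the distal carbon of a 2,3-epoxy alcohol. C2 is shielded by the quaternary C1 and deactivated by O1.
- A carboxylate nucleophile leaves O3 and O2 already differentiated, which opening with water would not.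
- The forward step must be C3-selective and must outrun participation by the C7 benzoate.

**10 from 8 and 9.** Both C–O bonds of the oxirane (C2–O and C3–O) are cut, with cumene hydroperoxide 9 as the oxygen source.
- This removes all three stereocentres and leads to an achiral precursor that already holds every carbon and the C7 benzoate of 17.
- Neighbouring cuts are less suitable. Dihydroxylation would give a cis O2/O3 pair, normally anti to O1. An undirected chiral dioxirane would lose the link between the C1 hydroxyl and the face attacked.
- The forward reaction must choose one of two enantiotopic alkenes (the ligand), the α face (the tether to O1) and stop after one oxidation, all without acid.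

**8 from 6 and 7, 6 from 5, 5 from 3 through 4, 3 from 2, and 2 from 1.**
- The benzoyl–O7 bond is cut (primary against tertiary hydroxyl).
- The C7 alcohol is traced to the ester 5.
- The C1–O bond is cut back to the dienolate 4 of ester 3. Cross-conjugated dienolates of this type take electrophiles at C1.
- Ester 3 comes from the Birch product 2 of benzoic acid 1.
- No cheaper source holds all seven carbons, and dearomatisation puts the two alkenes where the key step needs them.

## Roads not taken

**Alternative 1:** The cut is the ring bond C1–C2.
- Forward key step: D-galactose A1 would be turned into the open-chain keto-aldehyde A2. C7 is added at the anomeric carbon, which becomes the ketone C1, and the primary alcohol end is oxidised to the aldehyde C2. SmI2 then reduces the aldehyde to a ketyl that adds to the ketone and closes the carbocycle as the cis-diol A3.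
- Merits: the absolute configuration comes from the starting sugar and is not induced. Samarium chelation gives the cis O1/O2 relation of 17. Both new hydroxyls would stand anti to their alkoxy neighbours at C3 and C6, the usual preference of such closures. The pseudo-symmetric C3–C6 pattern of the sugar opens either enantiomeric series through the choice of which end becomes C1.
- Weak points: A3 carries oxygen on all six ring carbons, whereas 17 has an alkene at C4=C5 and chlorine at C6. Two oxygens are carried along only to be deleted (acetonide removal, then a Corey–Winter type olefination) and a third is exchanged. O6 in A3 is β, the face of the chlorine, so the exchange needs net retention and hence the same epoxide detour as steps 10 and 11. Four kinds of protecting group must be placed on a hexose in a set order. Both benzyl ethers must be swapped for other groups before the alkene and the chloride exist, because hydrogenolysis would remove these too.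
- Comparison: this road is safer in absolute stereochemistry. It is far longer, and most of its steps are protecting-group or redox adjustments. The chosen plan gets the C7 frame in one step from 1 and spends a single mask. Against the certainty of the chiral pool it can set only that economy, and it accepts a catalyst-controlled step whose selectivity is not assured.

**Alternative 2:** The cut removes O1 and O2 and goes straight back to benzoic acid 1.
- Forward key step: whole cells of a blocked mutant of Ralstonia eutropha (benzoate 1,2-dioxygenase active, diol dehydrogenase absent) add one O2 across C1–C2 and give the diene diol acid A4.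
- Merits: in one step from 1 all seven carbons are in place. O1 and O2 are cis, with the absolute configuration that 17 needs at C1 and C2, and the enantiomeric purity of an enzymatic oxidation is very high. The diene C3=C4–C5=C6 is ready for 1,4-functionalisation.
- Weak points: the strain and the fermentation are not off-the-shelf items, and only one enantiomer is accessible. A4 aromatises readily by loss of water or CO2. The carboxyl group has to be reduced in the presence of the diene diol, which costs an acetonide on and off. The harder half of the problem remains, because O3 and Cl must both enter on the β face and the two diene termini must be told apart. A [4+2] addition of singlet oxygen would give O3 and O6 both β, so two similar allylic alcohols must be differentiated and C6 must again be substituted with net retention.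
- Comparison: at the front this road is clearly better, needing one step against six to reach a compound with C1 and C2 set, and with better enantiopurity. With the organism at hand it would probably be the shorter synthesis. The chosen plan sets three things against this. Its key step fixes C3 as well. C3 and C6 are chemically distinct from the start (epoxide carbon against alkene carbon). Only purchasable reagents are needed, and either enantiomer follows from the choice of ligand.

**Alternative 3:** The cuts are C3–O and C6–Cl together.
- Forward key step: Pd(OAc)2 with LiCl, LiOAc and p-benzoquinone in acetic acid would add acetate to C3 and chloride to C6 of the dienediol acetonide A5. This gives the chloroacetate A6 with the alkene moved to C4=C5.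
- Merits: one step installs both heteroatoms, already differentiated, in the cis-1,4 relation that 17 has. O3 arrives as the same acetate that 16 carries.
- Weak points: both nucleophiles attack anti to divalent palladium, so β entry requires the metal on the α face, under the folded acetonide. If the metal takes the more open β face, as reagents normally do with such acetonides, both new centres come out epimeric to 17. Acetate must choose C3 over C6. Chloride must then attack the allyl terminus C6 next to the quaternary C1 and not C4. The allylic chloride can re-ionise on palladium and lose its configuration. A5 must itself be enantiopure, so this road leans on A4 or on a resolution. It still has to hydrolyse an acetonide beside an allylic chloride, benzoylate O2 selectively and remove the acetate.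
- Comparison: in bond economy at the end it is better, needing one step where the chosen route needs steps 9 to 11. The chosen plan answers with three classical operations, each fixed in outcome by an anti-periplanar geometry in one well-defined chair, and with its own source of chirality.

Key step: step 6

Assumption: the route is written for the enantiomer of the bishydroxamic acid ligand that selects the alkene leading to (1R,2R,6R)-10. The sense of induction on this ring dienol is not assigned in advance; both enantiomers of the ligand are equally available.

## Route

Step 1
Reactants: 1 benzoic acid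
Product: 2 cyclohexa-2,5-diene-1-carboxylic acid
Conditions: Na, NH3(l), EtOH, −33 °C; NH4Cl; then HCl aq to pH 3, 0 °C
Reagents that add atoms: none
Why: Birch reduction; the carboxylate steers protonation to the ipso and para carbons, so the skipped 2,5-diene is the kinetic product. No stereocentre is formed.

Step 2
Reactants: 2 cyclohexa-2,5-diene-1-carboxylic acid
Product: 3 methyl cyclohexa-2,5-diene-1-carboxylate
Conditions: MeOH, H2SO4 (cat.), reflux
Reagents that add atoms: methanol, CO
Why: Fischer esterification; catalytic acid in methanol does not protonate the isolated alkenes, and the ester allows clean mono-enolisation in the next step.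

Step 3
Reactants: 3 methyl cyclohexa-2,5-diene-1-carboxylate
Product: 5 methyl 1-hydroxycyclohexa-2,5-diene-1-carboxylate, via potassium dienolate 4 (not isolated)
Conditions: KN(SiMe3)2, THF, −78 °C; then 2-(benzenesulfonyl)-3-phenyloxaziridine, −78 °C; NH4Cl aq
Reagents that add atoms: 2-(benzenesulfonyl)-3-phenyloxaziridine, O=S(=O)(N1OC1c1ccccc1)c1ccccc1
Why: Davis oxidation of an ester enolate; the cross-conjugated dienolate 4 takes electrophiles at C1, as in Birch alkylations, and the oxaziridine passes on oxygen at low temperature without a radical chain that could aromatise the ring. The ester at C1 retards ionisation of the new C1–O bond, and the product is achiral.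

Step 4
Reactants: 5 methyl 1-hydroxycyclohexa-2,5-diene-1-carboxylate
Product: 6 1-(hydroxymethyl)cyclohexa-2,5-dien-1-ol
Conditions: LiAlH4, Et2O, 0 °C; then H2O, NaOH aq
Reagents that add atoms: none
Why: Hydride reduction of an ester leaves isolated alkenes untouched, and the basic work-up keeps the acid-labile bis-allylic carbinol from losing water.

Step 5
Reactants: 6 1-(hydroxymethyl)cyclohexa-2,5-dien-1-ol; 7 benzoyl chloride
Product: 8 (1-hydroxycyclohexa-2,5-dien-1-yl)methyl benzoate
Conditions: 7 (1.05 equiv), Et3N, 4-dimethylaminopyridine (cat.), CH2Cl2, −20 °C
Reagents that add atoms: benzoyl chloride 7, O=C(Cl)c1ccccc1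
Why: Acylation takes the primary hydroxyl in preference to the tertiary one on steric grounds, and the amine keeps the medium non-acidic. The C7 benzoate belongs to the target, so no protecting group is spent.

Step 6
Reactants: 8 (1-hydroxycyclohexa-2,5-dien-1-yl)methyl benzoate; 9 cumene hydroperoxide
Product: 10 [(1R,2R,6R)-2-hydroxy-7-oxabicyclo[4.1.0]hept-3-en-2-yl]methyl benzoate (C2–C3 epoxide on the α face; cis to the C1 hydroxyl)
Conditions: Hf(OtBu)4 (10 mol %), trans-N,N'-dihydroxy-N,N'-bis(diphenylacetyl)cyclohexane-1,2-diamine (12 mol %, the enantiomer that leads to 10), 9 (1.1 equiv), MgO, 4 Å MS, toluene, 0 °C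
Reagents that add atoms: cumene hydroperoxide 9, CC(C)(OO)c1ccccc1
Why: Alkoxide exchange places the C1 alkoxide of 8 and the cumyl peroxide on tetravalent hafnium inside the C2-symmetric bishydroxamate pocket, and the metal-activated peroxide oxygen is passed intramolecularly to the alkene in one concerted transfer. The closest known reaction type is the Hf(OtBu)4–bishydroxamic acid epoxidation of tertiary allylic alcohols, together with the desymmetrising epoxidation of divinyl carbinols by metal complexes of the same ligand family. The oxirane closes in a single [2+1] event in which C2–O and C3–O form together on one face, so the cis ring alkene becomes a cis-fused 7-oxabicyclo[4.1.0]heptene and no exo or endo choice arises. C2 and C3 are set relative to C1 by the tether, because an oxygen held on the same metal as the C1 alkoxide can reach only the α face. C1 becomes stereogenic through the choice between C2=C3 and C6=C5, which the ligand alone makes. The step needs group selectivity (ligand), face selectivity (tether) and mono-oxidation; the last is served by about one equivalent of 9 and by the fact that the minor enantiomer of 10 still carries the alkene the catalyst prefers, so a second, matched epoxidation consumes it and the enantiomeric purity of 10 should rise with conversion. The non-acidic medium with MgO as acid scavenger and the electron-withdrawing C7 benzoate hold back ionisation at C1 and aromatisation.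

Step 7
Reactants: 10 [(1R,2R,6R)-2-hydroxy-7-oxabicyclo[4.1.0]hept-3-en-2-yl]methyl benzoate
Product: 11 [(1R,5S,6R)-5-acetoxy-1,6-dihydroxycyclohex-2-en-1-yl]methyl benzoate (O1 and O2 α; C3 acetate β; alkene C5=C6)
Conditions: AcOH, Ti(OiPr)4 (1.5 equiv), CH2Cl2, 0 °C to rt; tartaric acid aq
Reagents that add atoms: acetic acid, CC(=O)O
Why: Ti(OiPr)4-mediated opening of a 2,3-epoxy alcohol by a carboxylic acid; titanium bridges the cis C1 alkoxide and the epoxide oxygen, and acetate attacks the distal carbon C3 from the β face in an SN2 sense, which inverts C3 and sets the trans O2/O3 pair. C2 is shielded by the quaternary C1 and deactivated by O1, so substrate bias and chelation point the same way.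

Step 8
Reactants: 11 [(1R,5S,6R)-5-acetoxy-1,6-dihydroxycyclohex-2-en-1-yl]methyl benzoate; 7 benzoyl chloride
Product: 12 [(1R,5S,6R)-5-acetoxy-6-(benzoyloxy)-1-hydroxycyclohex-2-en-1-yl]methyl benzoate
Conditions: 7, pyridine, 4-dimethylaminopyridine (cat.), CH2Cl2, 0 °C to rt
Reagents that add atoms: benzoyl chloride 7, O=C(Cl)c1ccccc1
Why: Acylation of the secondary C2 hydroxyl in preference to the tertiary C1 hydroxyl; no C–O bond at a stereocentre is broken. Crude 11 is used at once to limit acetyl migration.

Step 9
Reactants: 12 [(1R,5S,6R)-5-acetoxy-6-(benzoyloxy)-1-hydroxycyclohex-2-en-1-yl]methyl benzoate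
Product: 13 [(1R,2S,3S,5S,6R)-5-acetoxy-6-(benzoyloxy)-2,3-dibromo-1-hydroxycyclohexyl]methyl benzoate (C6–Br β and C5–Br α; both axial)
Conditions: Br2, Et4NBr, CH2Cl2, −78 °C, dark
Reagents that add atoms: bromine, BrBr
Why: Electrophilic anti addition under the Fürst–Plattner rule; in the half-chair of 12 with O2, O3 and C7 equatorial, a β-bromonium ion is opened by bromide at the unhindered C5 from the α face, which is both the diaxial and the sterically preferred path and sets C6 (Br β) and C5 (Br α). Added bromide is meant to outrun participation by the neighbouring esters.

Step 10
Reactants: 13 [(1R,2S,3S,5S,6R)-5-acetoxy-6-(benzoyloxy)-2,3-dibromo-1-hydroxycyclohexyl]methyl benzoate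
Product: 15 [(1S,2R,3S,6S)-3-acetoxy-2-(benzoyloxy)-7-oxabicyclo[4.1.0]hept-4-en-1-yl]methyl benzoate, via bromo epoxide 14 (not isolated)
Conditions: 1,8-diazabicyclo[5.4.0]undec-7-ene (DBU, 3 equiv), THF, 0 to 40 °C
Reagents that add atoms: none
Why: Bromohydrin closure followed by E2 elimination, the dibromide–amidine sequence long used for arene oxides and epoxycyclohexenes; the axial O1 displaces the axial C6 bromide with inversion (3-exo-tet, C6–O α) and the axial C5 bromide leaves with the axial β hydrogen at C4. C1 has no hydrogen, and elimination towards C6 would place a double bond on an oxirane carbon, so the alkene can form only at C4=C5.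

Step 11
Reactants: 15 [(1S,2R,3S,6S)-3-acetoxy-2-(benzoyloxy)-7-oxabicyclo[4.1.0]hept-4-en-1-yl]methyl benzoate
Product: 16 [(1R,2R,5S,6R)-5-acetoxy-6-(benzoyloxy)-2-chloro-1-hydroxycyclohex-3-en-1-yl]methyl benzoate (C6–Cl β; trans to the C1 hydroxyl)
Conditions: HCl (1 M in Et2O), CH2Cl2, −40 to 0 °C
Reagents that add atoms: hydrogen chloride, Cl
Why: Acid-promoted SN2 opening of a vinyl epoxide at its secondary allylic carbon; chloride enters C6 from the β face anti to the C6–O bond (the second inversion at C6) and gives the trans-diaxial chlorohydrin directly in the half-chair with all other groups equatorial. C1 is tertiary and flanked by two acyloxy-bearing carbons, so it should neither ionise nor accept chloride.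

Step 12
Reactants: 16 [(1R,2R,5S,6R)-5-acetoxy-6-(benzoyloxy)-2-chloro-1-hydroxycyclohex-3-en-1-yl]methyl benzoate
Product: 17 [(1R,2R,5S,6R)-6-(benzoyloxy)-2-chloro-1,5-dihydroxycyclohex-3-en-1-yl]methyl benzoate (the target; 1R,2R,3S,6R in the route numbering)
Conditions: HCl (1.25 M in MeOH), CH2Cl2, 0 °C to rt
Reagents that add atoms: none
Why: Acid-catalysed transesterification, in which acetates are methanolysed much faster than benzoates; an acidic medium neither closes the chlorohydrin nor drives acyl migration. No stereocentre is touched.

## Compound list

1 | benzoic acid | O=C(O)c1ccccc1 | starting material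
2 | cyclohexa-2,5-diene-1-carboxylic acid | O=C(O)C1C=CCC=C1 | intermediate
3 | methyl cyclohexa-2,5-diene-1-carboxylate | COC(=O)C1C=CCC=C1 | intermediate
4 | potassium dienolate of 3 (not isolated) | COC([O-])=C1C=CCC=C1.[K+] | intermediate
5 | methyl 1-hydroxycyclohexa-2,5-diene-1-carboxylate | COC(=O)C1(O)C=CCC=C1 | intermediate
6 | 1-(hydroxymethyl)cyclohexa-2,5-dien-1-ol | OCC1(O)C=CCC=C1 | intermediate
7 | benzoyl chloride | O=C(Cl)c1ccccc1 | starting material
8 | (1-hydroxycyclohexa-2,5-dien-1-yl)methyl benzoate | O=C(OCC1(O)C=CCC=C1)c1ccccc1 | intermediate
9 | cumene hydroperoxide | CC(C)(OO)c1ccccc1 | starting material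
10 | [(1R,2R,6R)-2-hydroxy-7-oxabicyclo[4.1.0]hept-3-en-2-yl]methyl benzoate | O=C(OC[C@]1(O)C=CC[C@@H](O2)[C@H]12)c1ccccc1 | intermediate
11 | [(1R,5S,6R)-5-acetoxy-1,6-dihydroxycyclohex-2-en-1-yl]methyl benzoate | O=C(OC[C@]1(O)C=CC[C@H](OC(C)=O)[C@H]1O)c1ccccc1 | intermediate
12 | [(1R,5S,6R)-5-acetoxy-6-(benzoyloxy)-1-hydroxycyclohex-2-en-1-yl]methyl benzoate | O=C(OC[C@]1(O)C=CC[C@H](OC(C)=O)[C@H]1OC(=O)c1ccccc1)c1ccccc1 | intermediate
13 | [(1R,2S,3S,5S,6R)-5-acetoxy-6-(benzoyloxy)-2,3-dibromo-1-hydroxycyclohexyl]methyl benzoate | O=C(OC[C@]1(O)[C@H](Br)[C@@H](Br)C[C@H](OC(C)=O)[C@H]1OC(=O)c1ccccc1)c1ccccc1 | intermediate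
14 | [(1R,2R,3S,5S,6R)-3-acetoxy-2-(benzoyloxy)-5-bromo-7-oxabicyclo[4.1.0]heptan-1-yl]methyl benzoate (not isolated) | O=C(OC[C@]12O[C@H]1[C@@H](Br)C[C@H](OC(C)=O)[C@H]2OC(=O)c1ccccc1)c1ccccc1 | intermediate
15 | [(1S,2R,3S,6S)-3-acetoxy-2-(benzoyloxy)-7-oxabicyclo[4.1.0]hept-4-en-1-yl]methyl benzoate | O=C(OC[C@]12O[C@H]1C=C[C@H](OC(C)=O)[C@H]2OC(=O)c1ccccc1)c1ccccc1 | intermediate
16 | [(1R,2R,5S,6R)-5-acetoxy-6-(benzoyloxy)-2-chloro-1-hydroxycyclohex-3-en-1-yl]methyl benzoate | O=C(OC[C@]1(O)[C@H](Cl)C=C[C@H](OC(C)=O)[C@H]1OC(=O)c1ccccc1)c1ccccc1 | intermediate
17 | [(1R,2R,5S,6R)-6-(benzoyloxy)-2-chloro-1,5-dihydroxycyclohex-3-en-1-yl]methyl benzoate | O=C(OC[C@]1(O)[C@H](Cl)C=C[C@H](O)[C@H]1OC(=O)c1ccccc1)c1ccccc1 | target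

## Step count and least certain steps

Total step count: 12. Longest linear sequence: 12 steps, from 1 to 17; 7 and 9 are purchased.

**Step 6 (key step).**
- Risk: the most likely failure is poor discrimination between the two enantiotopic alkenes. Both are cis-disubstituted ring alkenes held equally close to the metal, and the ligand has mostly been proven on open-chain carbinols. Lewis-acid ionisation at C1 with loss of water and aromatisation, and over-oxidation, are the other dangers.
- Fallback: this replaces catalyst control by separation of covalent diastereomers and sets out from 6. The primary hydroxyl is esterified with (S)-2-methoxy-2-phenylacetic acid (carbodiimide, catalytic 4-dimethylaminopyridine) to give the dienol ester F1. Hydroxyl-directed mono-epoxidation with VO(acac)2 and tBuOOH gives the two syn epoxides. After separation, the isomer with the ring configuration of 10, the epoxy ester F2, is methanolysed with K2CO3 in MeOH to the epoxy diol F3. Benzoylation of the primary hydroxyl of F3 with 7 returns to the route at 10. At most half of the material is used.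

**Step 3.**
- Risk: electron transfer from the electron-rich dienolate to the oxidant, or base-induced 1,4-elimination from the product alkoxide, would aromatise the ring. Addition of the enolate to the sulfonimine by-product would consume material.
- Fallback: a neutral nucleophile is oxidised in a Rubottom oxidation, starting from 3. LiN(iPr)2 and Me3SiCl give the silyl ketene acetal F4. Buffered m-chloroperbenzoic acid attacks its far more electron-rich exocyclic double bond and, after silyl migration, gives the α-silyloxy ester F5. Citric acid in MeOH releases 5.

**Step 9.**
- Risk: capture of the bromonium ion by the carbonyl oxygen of the C7 benzoate (a six-membered acyloxonium path at C6), or erosion of diaxial control if the minor half-chair reacts, would lower the selectivity.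
- Fallback: the C6 substituent is installed as oxygen on the β face. It starts from 12 and uses the face preference that the half-chair imposes on an ene reaction. Photo-oxygenation (O2, tetraphenylporphyrin, light, CH2Cl2) takes the pseudoaxial β hydrogen at C4 and gives the 6β-hydroperoxide F6 with the alkene at C4=C5. PPh3 reduces it to the 6β-alcohol F7. Methanesulfonic anhydride and Et3N give the allylic 6β-mesylate F8 without free chloride, and DBU lets the anti O1 close the epoxide, rejoining the route at 15.

**Step 11.**
- Risk: chloride may attack the allylic terminus C4 with allylic shift. The protonated epoxide may open through an ion pair with partial retention. The C7 benzoate may take part at C6.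
- Fallback: the C6–Cl bond is made by addition and never displaced, starting from 12. Et3SiOTf and 2,6-lutidine give the C1 triethylsilyl ether F9, which blocks epoxide closure. Et4NCl3 adds chlorine anti and diaxially to give the dichloride F10 (C6–Cl β, C5–Cl α). DBU in warm toluene removes the axial C5 chloride with the axial C4 hydrogen and gives the allylic chloride F11. Methanolic HCl then cleaves the silyl ether and the acetate together and arrives at 17.

**Step 12.**
- Risk: cleavage of the hindered secondary acetate may be too slow relative to loss of the primary C7 benzoate, and the allylic chloride may solvolyse during the long exposure.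
- Fallback: the order of the last two operations is reversed, starting from 15, which has no chlorohydrin and tolerates mild base. Mg(OMe)2 in MeOH at 0 °C removes the acetate in preference to the benzoates and gives the hydroxy vinyl epoxide F12. HCl in Et2O is then added as the very last operation, as in step 11, and leads directly to 17.

## Further compounds

F1 | step 6 | (1-hydroxycyclohexa-2,5-dien-1-yl)methyl (S)-2-methoxy-2-phenylacetate | CO[C@H](C(=O)OCC1(O)C=CCC=C1)c1ccccc1
F2 | step 6 | [(1R,2R,6R)-2-hydroxy-7-oxabicyclo[4.1.0]hept-3-en-2-yl]methyl (S)-2-methoxy-2-phenylacetate | CO[C@H](C(=O)OC[C@]1(O)C=CC[C@@H](O2)[C@H]12)c1ccccc1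
F3 | step 6 | (1R,2R,6R)-2-(hydroxymethyl)-7-oxabicyclo[4.1.0]hept-3-en-2-ol | OC[C@]1(O)C=CC[C@@H](O2)[C@H]12
F4 | step 3 | [cyclohexa-2,5-dien-1-ylidene(methoxy)methoxy]trimethylsilane | COC(O[Si](C)(C)C)=C1C=CCC=C1
F5 | step 3 | methyl 1-(trimethylsilyloxy)cyclohexa-2,5-diene-1-carboxylate | COC(=O)C1(O[Si](C)(C)C)C=CCC=C1
F6 | step 9 | 6β-hydroperoxide: analogue of 16 with OOH in place of Cl at C6 | O=C(OC[C@]1(O)[C@H](OO)C=C[C@H](OC(C)=O)[C@H]1OC(=O)c1ccccc1)c1ccccc1
F7 | step 9 | 6β-alcohol: analogue of 16 with OH in place of Cl at C6 | O=C(OC[C@]1(O)[C@H](O)C=C[C@H](OC(C)=O)[C@H]1OC(=O)c1ccccc1)c1ccccc1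
F8 | step 9 | 6β-mesylate: analogue of 16 with OSO2Me in place of Cl at C6 | O=C(OC[C@]1(O)[C@H](OS(C)(=O)=O)C=C[C@H](OC(C)=O)[C@H]1OC(=O)c1ccccc1)c1ccccc1
F9 | step 11 | C1 triethylsilyl ether of 12 | O=C(OC[C@]1(O[Si](CC)(CC)CC)C=CC[C@H](OC(C)=O)[C@H]1OC(=O)c1ccccc1)c1ccccc1
F10 | step 11 | 5α,6β-dichloride of F9 | O=C(OC[C@]1(O[Si](CC)(CC)CC)[C@H](Cl)[C@@H](Cl)C[C@H](OC(C)=O)[C@H]1OC(=O)c1ccccc1)c1ccccc1
F11 | step 11 | C1 triethylsilyl ether of 16 | O=C(OC[C@]1(O[Si](CC)(CC)CC)[C@H](Cl)C=C[C@H](OC(C)=O)[C@H]1OC(=O)c1ccccc1)c1ccccc1
F12 | step 12 | [(1S,2R,3S,6S)-2-(benzoyloxy)-3-hydroxy-7-oxabicyclo[4.1.0]hept-4-en-1-yl]methyl benzoate | O=C(OC[C@]12O[C@H]1C=C[C@H](O)[C@H]2OC(=O)c1ccccc1)c1ccccc1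
A1 | alternative 1 | D-galactose (open-chain form) | C([C@H]([C@@H]([C@@H]([C@H](C=O)O)O)O)O)O
A2 | alternative 1 | open-chain keto-aldehyde (C1 ketone, C2 aldehyde, C3 silyl ether, C4,C5-acetonide, C6 and C7 benzyl ethers) | c1ccccc1COCC(=O)[C@H](OCc2ccccc2)[C@H]3OC(C)(C)O[C@H]3[C@H](O[Si](C)(C)C(C)(C)C)C=O
A3 | alternative 1 | cyclitol cis-diol from the pinacol closure | c1ccccc1COC[C@]2(O)[C@H](OCc3ccccc3)[C@H]3OC(C)(C)O[C@H]3[C@H](O[Si](C)(C)C(C)(C)C)[C@H]2O
A4 | alternative 2 | (1S,2R)-1,2-dihydroxycyclohexa-3,5-diene-1-carboxylic acid | OC(=O)[C@]1(O)C=CC=C[C@H]1O
A5 | alternative 3 | dienediol acetonide C7 benzoate | O=C(OC[C@]1(OC(C)(C)O2)C=CC=C[C@H]12)c1ccccc1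
A6 | alternative 3 | C3-acetoxy C6-chloro cyclohexene acetonide C7 benzoate | O=C(OC[C@]1(OC(C)(C)O2)[C@H](Cl)C=C[C@H](OC(C)=O)[C@H]12)c1ccccc1
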